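**Retrosynthetic overview**

1. Ring disconnection (C1–C6 bond of each ε-ring): both rings go back to one acyclic dienone, (3E,5E)-pseudoionone 1. Forward, a chiral-acid-controlled proton-initiated closure (protonation at C2, C1–C6 bond formation, loss of H-4) gives (R)-α-ionone 2 and sets C6 directly, without resolution.
2. C9–C10 disconnection: C10 and C11 are added as a vinyl nucleophile to the C9 carbonyl of 2 (alkoxide 3, alcohol 4), then transposed to the C15 phosphonium salt 5.
3. C11=C12 and C11′=C12′ disconnection (C15 + C10 + C15): two molecules of 5 and the C10 dialdehyde 6, through ylide 7, C25 aldehyde 8 and the 11Z-containing isomer mixture 9, give the target 10.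
4. Order of ring formation: both ε-rings are closed first, in step 1 (two molecules of 2 per molecule of 10), while the diene is still tied to a carbonyl group. On a preformed lycopene-type polyene, acid would protonate the chain (C5) instead of the isopropylidene group and lead to retro and five-membered 2,6-cyclo products. No ring is formed later.

Assumption 1: compound 1 is the (3E,5E) isomer of pseudoionone in ≥95% isomeric purity (bought as such or fractionated from the technical E/Z mixture).
Assumption 2: the enantiomer of the chiral acid that delivers (6R) is chosen from the sense shown by a first trial run.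

Carotenoid numbering (ring C1–C6, chain C7–C15) is used throughout.

**Route**

Step 1
Reactants: 1 (3E,5E)-pseudoionone [(3E,5E)-6,10-dimethylundeca-3,5,9-trien-2-one]
Product: 2 (R)-α-ionone [(3E)-4-[(1R)-2,6,6-trimethylcyclohex-2-en-1-yl]but-3-en-2-one]
Conditions: chiral IDPi acid HN[P(=NSO2CF3)(O2C20H10Ar2)]2 (O2C20H10Ar2 = 3,3′-diaryl-BINOLate, Ar = 3,5-(CF3)2C6H3; 5 mol%) of the sense that gives (R)-2, (CF3)3COH, 0.1 M, 0 → 20 °C, Ar, 24–48 h; Et3N quench at about 90% conversion; chromatography
Reagents that add atoms: none
Why: Proposed new method: this is a proton-initiated cation–olefin monocyclisation in which the confined chiral acid protonates C2 of the isopropylidene group while C1 bonds to C6 of the chair-folded 5E-alkene, and the chiral counter-anion sitting over the new C5 cation removes the nearest proton (H-4) under kinetic control to give the Δ4 (ε-type) alkene, so the enantiotopic face of C5=C6 selected in the catalyst pocket fixes C6 as R, the dienone carbonyl keeps the diene itself from being C-protonated, and the closest known reaction types are the H3PO4 cyclisation of pseudoionone to racemic α-ionone and imidodiphosphorimidate-catalysed enantioselective proton-initiated polyene cyclisations in fluorinated alcohols.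

Step 2
Reactants: 2 (R)-α-ionone
Product: 5 [(2E,4E)-3-methyl-5-[(1R)-2,6,6-trimethylcyclohex-2-en-1-yl]penta-2,4-dien-1-yl]triphenylphosphonium bromide, via bromomagnesium alkoxide 3 (not isolated), via vinyl-α-ionol 4 (not isolated)
Conditions: CH2=CHMgBr (1.15 equiv), THF, −20 → 0 °C; then MeOH, PPh3 (1.05 equiv), 48% aq HBr (2.2 equiv), 0 °C → rt, 16 h, same flask; extraction (CH2Cl2/H2O), crystallisation (EtOAc/acetone)
Reagents that add atoms: CH2=CHMgBr (vinylmagnesium bromide), C=C[Mg]Br; triphenylphosphine, c1ccc(cc1)P(c1ccccc1)c1ccccc1; hydrogen bromide, Br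
Why: Grignard 1,2-addition to the enone carbonyl is followed in the same flask by acid ionisation of the tertiary bis-allylic alcohol to a pentadienyl cation that PPh3 traps at the unhindered terminus C11 (SN1/SN2′ allylic transposition, the standard C15 Wittig-salt formation of ionone chemistry), which leaves C6 untouched, removes the mixed C9 carbinol centre of 3 and 4, and gives the 9E salt on crystallisation.

Step 3
Reactants: 5 C15 phosphonium bromide (2.15 equiv); 6 (2E,4E,6E)-2,7-dimethylocta-2,4,6-trienedial (C10 dialdehyde)
Product: 10 (6R,6′R)-ε,ε-carotene, via phosphorus ylide 7 (not isolated), via C25 apo-aldehyde 8 (not isolated), via 11Z/11′Z isomer mixture 9 (not isolated)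
Conditions: NaOMe (2.3 equiv), MeOH/CH2Cl2, −10 °C → rt, Ar, dark; then solvent switch to n-heptane, reflux, 6 h; crystallisation (CH2Cl2/MeOH)
Reagents that add atoms: none
Why: Two-fold Wittig olefination of the dialdehyde by the semi-stabilised allylic ylide builds C11=C12 and C11′=C12′ as E/Z mixtures and the hindered 11Z bonds then isomerise thermally to the all-E polyene, which crystallises, while no new stereocentre is formed, C6 and C6′ are not touched by methoxide at room temperature, and the two-fold coupling upgrades enantiomeric purity because the minor enantiomer of 5 ends up mainly in the meso (6R,6′S) diastereomer that stays in the mother liquor.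

**Compound list**

1 | (3E,5E)-pseudoionone, (3E,5E)-6,10-dimethylundeca-3,5,9-trien-2-one | CC(C)=CCC/C(C)=C/C=C/C(C)=O | starting material
2 | (R)-α-ionone, (3E)-4-[(1R)-2,6,6-trimethylcyclohex-2-en-1-yl]but-3-en-2-one | CC1=CCCC(C)(C)[C@H]1/C=C/C(C)=O | intermediate
3 | bromomagnesium (3RS,4E)-3-methyl-5-[(1R)-2,6,6-trimethylcyclohex-2-en-1-yl]penta-1,4-dien-3-olate (both C9 epimers) | CC1=CCCC(C)(C)[C@H]1/C=C/C(C)(C=C)O[Mg]Br | intermediate
4 | vinyl-α-ionol, (3RS,4E)-3-methyl-5-[(1R)-2,6,6-trimethylcyclohex-2-en-1-yl]penta-1,4-dien-3-ol (both C9 epimers) | CC1=CCCC(C)(C)[C@H]1/C=C/C(C)(O)C=C | intermediate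
5 | [(2E,4E)-3-methyl-5-[(1R)-2,6,6-trimethylcyclohex-2-en-1-yl]penta-2,4-dien-1-yl]triphenylphosphonium bromide | CC1=CCCC(C)(C)[C@H]1/C=C/C(C)=C/C[P+](c1ccccc1)(c1ccccc1)c1ccccc1.[Br-] | intermediate
6 | (2E,4E,6E)-2,7-dimethylocta-2,4,6-trienedial | O=C/C(C)=C/C=C/C=C(C)/C=O | starting material
7 | [(2E,4E)-3-methyl-5-[(1R)-2,6,6-trimethylcyclohex-2-en-1-yl]penta-2,4-dien-1-ylidene]triphenylphosphorane | CC1=CCCC(C)(C)[C@H]1/C=C/C(C)=C/C=P(c1ccccc1)(c1ccccc1)c1ccccc1 | intermediate
8 | (6R)-12′-apo-ε-caroten-12′-al, formed as an 11Z/11E mixture and drawn as the 11Z isomer, (2E,4E,6E,8Z,10E,12E)-2,7,11-trimethyl-13-[(1R)-2,6,6-trimethylcyclohex-2-en-1-yl]trideca-2,4,6,8,10,12-hexaenal | CC1=CCCC(C)(C)[C@H]1/C=C/C(C)=C/C=C\C(C)=C\C=C\C=C(C)\C=O | intermediate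
9 | crude ε,ε-carotene isomer mixture, drawn as its (6R,6′R,11Z,11′Z) component | CC1=CCCC(C)(C)[C@H]1/C=C/C(C)=C/C=C\C(C)=C\C=C\C=C(C)\C=C/C=C(C)/C=C/[C@H]1C(C)=CCCC1(C)C | intermediate
10 | (6R,6′R)-ε,ε-carotene, all-E | CC1=CCCC(C)(C)[C@H]1/C=C/C(C)=C/C=C/C(C)=C/C=C/C=C(C)/C=C/C=C(C)/C=C/[C@H]1C(C)=CCCC1(C)C | target

**Step count and risks**

Total step count: 3. Longest linear sequence: 3 (1 → 2 → 5 → 10).

Steps most likely to fail, most risky first:

Step 1. The enantioselective version of this cyclisation is new. The carbonyl group may tie up the acid and slow turnover, the cation may lose H-6 or a methyl proton (β- or γ-ionone), and the enantiomeric ratio may be modest. Fallback: starting from 1, the cyclisation is run under the classical α-selective conditions (85% H3PO4, 30–35 °C) to give racemic α-ionone F1. The enantiomers are then separated by preparative supercritical-fluid chromatography on an amylose tris(3,5-dimethylphenylcarbamate) phase (CO2/i-PrOH). The R enantiomer is 2, where the route is rejoined. The ring is still made by the same cation–olefin closure, but the stereocentre now comes from resolution instead of catalyst control.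

Step 3. The double Wittig reaction may stop at 8, give isomer mixtures that do not converge fully on heating, or leave meso material that co-crystallises. Fallback: starting from 4, which is isolated for this purpose after an aqueous NH4Cl work-up of the Grignard addition, PBr3 (cat. pyridine, Et2O, −20 °C) gives by SN2′ transposition (2E,4E)-5-bromo-3-methyl-1-[(1R)-2,6,6-trimethylcyclohex-2-en-1-yl]penta-1,3-diene F4. A Michaelis–Arbuzov reaction with P(OEt)3 (neat, 110 °C) turns it into diethyl [(2E,4E)-3-methyl-5-[(1R)-2,6,6-trimethylcyclohex-2-en-1-yl]penta-2,4-dien-1-yl]phosphonate F5. Its sodium salt (NaH, THF, −30 → 0 °C) undergoes a two-fold Horner–Wadsworth–Emmons reaction with 6, which is E-selective and gives 10 directly. The phosphonate carbanion replaces the ylide, so no separate isomerisation is needed.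

Step 2. The Grignard reagent may add 1,4 or deprotonate, the pentadienyl cation may lose H-6 to a retro-triene instead of being trapped, and the salt may carry too much 9Z isomer. Fallback: starting from 2, a Horner–Wadsworth–Emmons reaction with triethyl phosphonoacetate (NaH, THF, 0 °C → rt) gives ethyl (2E,4E)-3-methyl-5-[(1R)-2,6,6-trimethylcyclohex-2-en-1-yl]penta-2,4-dienoate F2, purified as the 9E isomer. Reduction with i-Bu2AlH (toluene, −78 °C) gives (2E,4E)-3-methyl-5-[(1R)-2,6,6-trimethylcyclohex-2-en-1-yl]penta-2,4-dien-1-ol F3. This primary allylic alcohol reacts with PPh3·HBr (MeOH, rt) to give 5, where the route is rejoined. The two carbons are added by olefination instead of vinyl addition, and no tertiary carbocation has to be transposed.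

**Further compounds**

F1 | step 1 | racemic α-ionone, (3E)-4-(2,6,6-trimethylcyclohex-2-en-1-yl)but-3-en-2-one | CC1=CCCC(C)(C)C1/C=C/C(C)=O
F2 | step 2 | ethyl (2E,4E)-3-methyl-5-[(1R)-2,6,6-trimethylcyclohex-2-en-1-yl]penta-2,4-dienoate | CC1=CCCC(C)(C)[C@H]1/C=C/C(C)=C/C(=O)OCC
F3 | step 2 | (2E,4E)-3-methyl-5-[(1R)-2,6,6-trimethylcyclohex-2-en-1-yl]penta-2,4-dien-1-ol | CC1=CCCC(C)(C)[C@H]1/C=C/C(C)=C/CO
F4 | step 3 | (2E,4E)-5-bromo-3-methyl-1-[(1R)-2,6,6-trimethylcyclohex-2-en-1-yl]penta-1,3-diene | CC1=CCCC(C)(C)[C@H]1/C=C/C(C)=C/CBr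
F5 | step 3 | diethyl [(2E,4E)-3-methyl-5-[(1R)-2,6,6-trimethylcyclohex-2-en-1-yl]penta-2,4-dien-1-yl]phosphonate | CC1=CCCC(C)(C)[C@H]1/C=C/C(C)=C/CP(=O)(OCC)OCC
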